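**Strategy.** The cyclohexenone ring is disconnected at C6–C7 and C8–C9 (spiro[4.5]decene numbering), leaving a cyclopentane whose quaternary C5 carries an acetyl group (C6) and a 1-oxopropan-2-yl arm (C10, C9). The key step stitches a two-carbon α-ethoxyvinyl anion between these two carbonyls in one flask: its carbanion carbon (C8) adds to the aldehyde under Felkin–Anh control, setting C9, and the resulting 2-ethoxyallyl enol ether carbon (C7) then attacks the acetyl ketone under TiCl4. It exploits the 1,4-relationship of the C6 ketone and the C9 aldehyde across C5 and C10. The precursor comes from (S)-limonene oxide by ring contraction, catalytic nitro-Michael addition, reduction and Nef reaction.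

Key step: step 9

Remark: atom labels C1–C10 follow the spiro[4.5]decane numbering of the target (C1 isobutyryloxy carbon, C3 isopropenyl carbon, C5 spiro atom, C6 methyl-bearing sp2 carbon, C7 vinyl CH, C8 ketone, C9 acetoxy carbon, C10 methyl-bearing sp3 carbon). (S)-Limonene oxide and (E)-1-nitroprop-1-ene are taken as purchasable.

**Step 1**
Reactants: 1 (4S)-limonene 1,2-oxide (cis/trans mixture)
Product: 3 (3S)-6-oxo-3-(prop-1-en-2-yl)heptanal, via limonene-1,2-diol 2 (not isolated)
Conditions: H5IO6 (1.1 equiv), THF/H2O, 0 °C → rt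
Reagents that add atoms: water, O
Why: Acid-mediated epoxide hydration followed by Malaprade glycol cleavage should convert both epoxide diastereomers into the same keto aldehyde, leaving the isopropenyl group and the C3 stereocentre untouched.

**Step 2**
Reactants: 3 (3S)-6-oxo-3-(prop-1-en-2-yl)heptanal
Product: 4 1-[(4R)-4-(prop-1-en-2-yl)cyclopent-1-en-1-yl]ethan-1-one
Conditions: KOH (0.2 equiv), MeOH/H2O, 0 °C → rt
Reagents that add atoms: none
Why: Hydroxide-mediated intramolecular aldol condensation, in which the enolate of the internal ketone methylene adds to the aldehyde (5-(enolexo)-exo-trig) and the aldol dehydrates to the conjugated acetylcyclopentene; no stereocentre is formed.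

**Step 3**
Reactants: 4 1-[(4R)-4-(prop-1-en-2-yl)cyclopent-1-en-1-yl]ethan-1-one
Product: 5 1-[(3R)-3-(prop-1-en-2-yl)-6-oxabicyclo[3.1.0]hexan-1-yl]ethan-1-one (epoxide epimers)
Conditions: 30% H2O2, NaOH (cat.), MeOH, 0 °C
Reagents that add atoms: hydrogen peroxide, OO
Why: Weitz–Scheffer epoxidation attacks only the electron-poor enone double bond, the isopropenyl group is inert, and the two new centres (expected mainly anti to isopropenyl) are both erased in step 4.

**Step 4**
Reactants: 5 epoxy ketone
Product: 6 (4S)-2-acetyl-4-(prop-1-en-2-yl)cyclopentan-1-one (keto/enol tautomers, C5 labile)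
Conditions: Pd(PPh3)4 (5 mol %), 1,2-bis(diphenylphosphino)ethane (5 mol %), toluene, 80 °C
Reagents that add atoms: none
Why: Isomerisation of an α,β-epoxy ketone to a 1,3-diketone by zerovalent palladium (oxidative addition into the Cα–O bond, β-hydride elimination of the C1 hydrogen, tautomerisation) should make C5 an enolisable carbon between two carbonyls.

**Step 5**
Reactants: 6 (4S)-2-acetyl-4-(prop-1-en-2-yl)cyclopentan-1-one; 7 (E)-1-nitroprop-1-ene
Product: 8 (2R,4S)-2-acetyl-2-[(2S)-1-nitropropan-2-yl]-4-(prop-1-en-2-yl)cyclopentan-1-one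
Conditions: 1-[3,5-bis(trifluoromethyl)phenyl]-3-[(1R,2R)-2-(dimethylamino)cyclohexyl]thiourea (10 mol %), toluene, −20 °C
Reagents that add atoms: none
Why: Bifunctional thiourea–amine catalysed Michael addition of the enolised 1,3-diketone, in which C5 is alkylated on the ring face anti to the C3 isopropenyl group and the hydrogen-bonded nitroalkene is attacked on the Re face of its C2 (the sense expected for this catalyst enantiomer), setting C10.

**Step 6**
Reactants: 8 Michael adduct
Product: 9 1-[(1S,2R,4S)-2-hydroxy-1-[(2S)-1-nitropropan-2-yl]-4-(prop-1-en-2-yl)cyclopentyl]ethan-1-one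
Conditions: LiBH(s-Bu)3 (2.2 equiv), THF, −78 °C; then AcOH, −78 °C
Reagents that add atoms: none
Why: Substrate-controlled ketone reduction, in which the bulky hydride should attack the ring carbonyl (open on the face syn to the flat acetyl group) faster than the acetyl carbonyl shielded by the quaternary carbon, so hydride enters anti to the branched nitroalkyl arm and the C1 hydroxyl ends cis to that arm and trans to isopropenyl.

**Step 7**
Reactants: 9 hydroxy nitro ketone
Product: 10 (1R,2S,4S)-2-acetyl-2-[(2S)-1-nitropropan-2-yl]-4-(prop-1-en-2-yl)cyclopentyl 2-methylpropanoate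
Conditions: (i-PrCO)2O (1.5 equiv), Sc(OTf)3 (5 mol %), MeCN, −20 → 0 °C
Reagents that add atoms: isobutyric anhydride, CC(C)C(=O)OC(=O)C(C)C
Why: Lewis acid catalysed acylation esterifies the hindered secondary alcohol with retention under non-basic conditions, so the acidic primary nitro group is not turned into a nitronate and the β-hydroxy ketone cannot undergo retro-aldol cleavage.

**Step 8**
Reactants: 10 nitro ester
Product: 12 (1R,2S,4S)-2-acetyl-2-[(2S)-1-oxopropan-2-yl]-4-(prop-1-en-2-yl)cyclopentyl 2-methylpropanoate, via sodium nitronate 11 (not isolated)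
Conditions: NaOMe (1.0 equiv), MeOH, −20 °C; then aq. TiCl3 (4 equiv), NH4OAc buffer (pH 5), 0 °C → rt
Reagents that add atoms: water, O
Why: Reductive Nef reaction, in which trivalent titanium reduces the nitronate to the imine and this hydrolyses at pH 5 to the aldehyde without touching ketone, ester or alkene and without epimerising C10, whose hydrogen is flanked by the quaternary centre.

**Step 9**
Reactants: 12 keto aldehyde
Product: 14 (1R,3S,5S,9R,10S)-6,9-dihydroxy-6,10-dimethyl-8-oxo-3-(prop-1-en-2-yl)spiro[4.5]decan-1-yl 2-methylpropanoate (C6 epimers), via lithium alkoxide 13 (not isolated)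
Conditions: CH2=C(OEt)Li (1.2 equiv, from ethyl vinyl ether and t-BuLi, THF, −78 → 0 °C), THF, −78 °C; then CH2Cl2, TiCl4 (3 equiv), −78 → −20 °C; aq. NaHCO3
Reagents that add atoms: 1-ethoxyvinyllithium, [Li]C(=C)OCC (made from ethyl vinyl ether, C=COCC, and t-BuLi); water, O
Why: 1-Ethoxyvinyllithium, an acetyl anion equivalent, adds chemoselectively to the aldehyde of 12 (the methyl ketone is neopentyl, the ester hindered) to give alkoxide 13 and the C8–C9 bond; after transmetalation with TiCl4 the 2-ethoxyallyl enol ether carbon C7 attacks the titanium-activated acetyl carbonyl in a Mukaiyama-type aldol addition, forming C6–C7, and aqueous work-up hydrolyses the ethoxycarbenium ion to the C8 ketone. The closest known reactions are the addition of α-alkoxyvinyllithiums to aldehydes and the Lewis acid mediated addition of enol ethers to ketones. The six-membered ring closes in the 6-(enolendo)-exo-trig mode. C9 is set by Felkin–Anh addition anti to the quaternary C5 substituent of the α-stereocentre C10, which gives the 9,10-trans arrangement; the C6 carbinol centre is not controlled and is removed in step 10. The step needs aldehyde-over-ketone selectivity in the first stage and, in the second, attack by C7 and not by the acetyl methyl group on the new carbonyl, which the preformed enol ether secures because no free C8 ketone exists until work-up. The titanium alkoxide at C9 is a poor leaving group, which should suppress ionisation to a 2-ethoxyallyl cation.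

**Step 10**
Reactants: 14 ketol
Product: 16 (1R,3S,5R,9R,10S)-9-(acetyloxy)-6,10-dimethyl-8-oxo-3-(prop-1-en-2-yl)spiro[4.5]dec-6-en-1-yl 2-methylpropanoate, via bis-acetate 15 (not isolated)
Conditions: Ac2O (4 equiv), DMAP (0.5 equiv), Et3N, CH2Cl2, rt → 40 °C
Reagents that add atoms: acetic anhydride, CC(=O)OC(C)=O
Why: DMAP-catalysed acetylation of both hydroxyls followed by E1cB loss of the tertiary β-acetoxy group should give the conjugated C6=C7 enone, and C9 should keep its configuration because the 9,10-trans acetate is expected to be the thermodynamically preferred epimer as well.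

**Compound list**
1 | (4S)-limonene 1,2-oxide, cis/trans mixture | CC12OC1C[C@H](CC2)C(C)=C | starting material
2 | (4S)-1-methyl-4-(prop-1-en-2-yl)cyclohexane-1,2-diol (diastereomer mixture) | CC1(O)C(O)C[C@H](CC1)C(C)=C | intermediate
3 | (3S)-6-oxo-3-(prop-1-en-2-yl)heptanal | CC(=O)CC[C@@H](CC=O)C(C)=C | intermediate
4 | 1-[(4R)-4-(prop-1-en-2-yl)cyclopent-1-en-1-yl]ethan-1-one | CC(=O)C1=CC[C@H](C1)C(C)=C | intermediate
5 | 1-[(3R)-3-(prop-1-en-2-yl)-6-oxabicyclo[3.1.0]hexan-1-yl]ethan-1-one (epoxide epimers) | CC(=O)C12OC1C[C@H](C2)C(C)=C | intermediate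
6 | (4S)-2-acetyl-4-(prop-1-en-2-yl)cyclopentan-1-one | CC(=O)C1C(=O)C[C@H](C1)C(C)=C | intermediate
7 | (E)-1-nitroprop-1-ene | C/C=C/[N+](=O)[O-] | starting material
8 | (2R,4S)-2-acetyl-2-[(2S)-1-nitropropan-2-yl]-4-(prop-1-en-2-yl)cyclopentan-1-one | C=C(C)[C@@H]1CC(=O)[C@@]([C@H](C)C[N+](=O)[O-])(C1)C(C)=O | intermediate
9 | 1-[(1S,2R,4S)-2-hydroxy-1-[(2S)-1-nitropropan-2-yl]-4-(prop-1-en-2-yl)cyclopentyl]ethan-1-one | C=C(C)[C@@H]1C[C@@H](O)[C@@]([C@H](C)C[N+](=O)[O-])(C1)C(C)=O | intermediate
10 | (1R,2S,4S)-2-acetyl-2-[(2S)-1-nitropropan-2-yl]-4-(prop-1-en-2-yl)cyclopentyl 2-methylpropanoate | C=C(C)[C@@H]1C[C@@H](OC(=O)C(C)C)[C@@]([C@H](C)C[N+](=O)[O-])(C1)C(C)=O | intermediate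
11 | sodium nitronate of 10 | [Na+].C=C(C)[C@@H]1C[C@@H](OC(=O)C(C)C)[C@@]([C@H](C)C=[N+]([O-])[O-])(C1)C(C)=O | intermediate
12 | (1R,2S,4S)-2-acetyl-2-[(2S)-1-oxopropan-2-yl]-4-(prop-1-en-2-yl)cyclopentyl 2-methylpropanoate | C=C(C)[C@@H]1C[C@@H](OC(=O)C(C)C)[C@@]([C@H](C)C=O)(C1)C(C)=O | intermediate
13 | lithium alkoxide of (1R,2S,4S)-2-acetyl-2-[(2S,3R)-4-ethoxy-3-hydroxypent-4-en-2-yl]-4-(prop-1-en-2-yl)cyclopentyl 2-methylpropanoate | [Li+].C=C(C)[C@@H]1C[C@@H](OC(=O)C(C)C)[C@@]([C@H](C)[C@@H]([O-])C(=C)OCC)(C1)C(C)=O | intermediate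
14 | (1R,3S,5S,9R,10S)-6,9-dihydroxy-6,10-dimethyl-8-oxo-3-(prop-1-en-2-yl)spiro[4.5]decan-1-yl 2-methylpropanoate (C6 epimers) | C=C(C)[C@@H]1C[C@@H](OC(=O)C(C)C)[C@@]2(C1)C(C)(O)CC(=O)[C@H](O)[C@H]2C | intermediate
15 | (1R,3S,5S,9R,10S)-6,9-bis(acetyloxy)-6,10-dimethyl-8-oxo-3-(prop-1-en-2-yl)spiro[4.5]decan-1-yl 2-methylpropanoate (C6 epimers) | C=C(C)[C@@H]1C[C@@H](OC(=O)C(C)C)[C@@]2(C1)C(C)(OC(C)=O)CC(=O)[C@H](OC(C)=O)[C@H]2C | intermediate
16 | (1R,3S,5R,9R,10S)-9-(acetyloxy)-6,10-dimethyl-8-oxo-3-(prop-1-en-2-yl)spiro[4.5]dec-6-en-1-yl 2-methylpropanoate | C=C(C)[C@@H]1C[C@@H](OC(=O)C(C)C)[C@@]2(C1)C(C)=CC(=O)[C@H](OC(C)=O)[C@H]2C | target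

**Step count.** Total: 10 steps. Longest linear sequence: 10 steps.

**Steps most likely to fail**

1. Step 9 (key step). The Lewis acid stage may fail through ionisation or elimination of the 2-ethoxyallyl unit, through hydrolysis of the enol ether before ring closure, through competing attack of the isopropenyl group on the activated ketone, or through loss of C9 configuration by an ene-type proton shift. Fallback, from 12: the 1-ethoxyvinyllithium adduct is quenched with Ac2O and the 2-ethoxyallyl acetate F1 is isolated. NBS in aqueous THF then converts the enol ether regiospecifically into the bromomethyl ketone F2. CrCl2 in THF effects an intramolecular Reformatsky-type aldol addition of the resulting enolate to the acetyl ketone, giving the ketol acetate F3. F3 is acetylated under the conditions of step 10, so the route is rejoined at 15.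

2. Step 5. Facial selectivity may be poor if the substrate bias at C5 (anti to isopropenyl) and the catalyst are mismatched, or the nitroalkene may be attacked on the wrong face, giving the C10 epimer. Fallback, from 6: addition–elimination with (E)-N,N-dimethyl-2-nitroethenamine installs a 2-nitrovinyl group at C5 anti to isopropenyl, giving the nitrovinyl diketone F4. Cu(OTf)2 with a chiral phosphoramidite ligand then catalyses conjugate addition of Me2Zn, so the C10 methyl group is delivered under ligand control, independently of the ring face already fixed. The route is rejoined at 8.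

3. Step 6. The hydride may not discriminate between the ring carbonyl and the acetyl carbonyl, or may attack the ring carbonyl from the face of the nitroalkyl arm.

**Further compounds**
F1 | step 9 | (1R,2S,4S)-2-acetyl-2-[(2S,3R)-3-(acetyloxy)-4-ethoxypent-4-en-2-yl]-4-(prop-1-en-2-yl)cyclopentyl 2-methylpropanoate | C=C(C)[C@@H]1C[C@@H](OC(=O)C(C)C)[C@@]([C@H](C)[C@@H](OC(C)=O)C(=C)OCC)(C1)C(C)=O
F2 | step 9 | (1R,2S,4S)-2-acetyl-2-[(2S,3R)-3-(acetyloxy)-5-bromo-4-oxopentan-2-yl]-4-(prop-1-en-2-yl)cyclopentyl 2-methylpropanoate | C=C(C)[C@@H]1C[C@@H](OC(=O)C(C)C)[C@@]([C@H](C)[C@@H](OC(C)=O)C(=O)CBr)(C1)C(C)=O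
F3 | step 9 | (1R,3S,5S,9R,10S)-9-(acetyloxy)-6-hydroxy-6,10-dimethyl-8-oxo-3-(prop-1-en-2-yl)spiro[4.5]decan-1-yl 2-methylpropanoate (C6 epimers) | C=C(C)[C@@H]1C[C@@H](OC(=O)C(C)C)[C@@]2(C1)C(C)(O)CC(=O)[C@H](OC(C)=O)[C@H]2C
F4 | step 5 | (2R,4S)-2-acetyl-2-[(E)-2-nitroethenyl]-4-(prop-1-en-2-yl)cyclopentan-1-one | C=C(C)[C@@H]1CC(=O)[C@@](/C=C/[N+](=O)[O-])(C1)C(C)=O
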